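**Remark on the chemistry:** the locants C1–C15 in the text and in the names of the spiro compounds are those fixed in the analysis below (chamigrane numbering); compounds 1, 2 and 6 are taken as purchasable.

## Analysis of the target

Target 23 is a spiro[5.5]undecane. Ring A is C6(spiro)–C7(=C14H2)–C8–C9–C10(Br)–C11(Me2); ring B is C6–C1–C2(Br)–C3(Me)(OH)–C4–C5. It has four stereocentres: C2 (R), C3 (R), C6 (R) and C10 (S). On ring A the C10 bromine is cis to C1, so in the chair with equatorial bromine C1 is equatorial and C5 axial. On ring B the C2 bromine lies on the face of C11 and the C3 hydroxyl on the face of C7; with C11 equatorial on ring B, bromine and hydroxyl are both equatorial (trans) and the C3 methyl is axial. The sensitive groups are the neopentyl secondary bromide at C10 (elimination, methyl shift), the bromohydrin (epoxide formation with base) and the exocyclic alkene (acid-induced migration into ring A). The difficulty is the quaternary spiro stereocentre C6: it sits between the fully substituted C11 and C7, and its two ring B arms differ only at a distance. The strategy rests on one feature: C6 can be the β carbon of a ring B cyclohexenone (C2 ketone, C1 α carbon) while its neighbour C7 carries the one-carbon unit C14. C6, C7, C14 and C1 can therefore be joined in a cyclobutane by a [2+2] photocycloaddition and opened again between C1 and C14.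

## Retrosynthetic reasoning

**23 to 22.** The C2–Br and C3–O bonds are cut together. A trans bromohydrin with bromine on the secondary and oxygen on the tertiary carbon is the Markovnikov hydroxybromination product of the C2=C3 alkene of 22. This is done last because the bromohydrin tolerates neither base nor phosphines. The forward step must put the bromonium ion on the C11 face of ring B and leave the C7=C14 alkene alone.

**22 to 21.** The C10–Br bond is traced back to a C10–O bond of opposite configuration. A secondary bromide beside a quaternary carbon is best made from an enantiopure carbinol by substitution with inversion, because the carbinol can be set early by an aldol reaction and carried protected as in 20. The forward step must be a clean SN2 displacement at a neopentyl centre.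

**20 to 13 (through 19 and 17).** The C2=C3 alkene with its C3 methyl is traced to the C2 ketone of 13. The ketone oxygen marks C2, and the only accessible α position, C3, takes the extra carbon. Going through the exocyclic enone 17 lets a conjugate hydride addition create the C2=C3 enolate without regiochemical choice; it is trapped as enol triflate 19 and reduced to 20.

**13 to 12.** The C1–C14 bond is reconnected and an acetate is placed on C7. In the forward direction the C2 ketyl cuts the strained bond next to it, and the C14 carbanion equivalent expels the acetate. This gives the methylidene and returns C1 as a methylene group. No olefination of a hindered ketone is needed.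

**12 to 11 (key disconnection).** The bonds C6–C7 and C1–C14 are cut. This opens ring A and the cyclobutane and leaves an enone tethered to an enol acetate. It is the only disconnection that forms the C6–C7 bond between two fully substituted carbons without a polar addition to C6. The forward photocycloaddition must give the straight adduct and set C6 under control of C10.

**11 to 10.** The enol acetate is traced to a terminal alkyne by removing the elements of a carboxylic acid O–H addition. The alkyne is inert to the basic steps before it, and the labile enol ester appears only just before irradiation.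

**10 to 8 (through 9).** The enone C1=C6 bond is cut by a retro-aldol condensation to the 1,5-diketone 9, masked as ketal 8. Only one six-membered aldol is possible in 9, so the regiochemistry of the ring closure is fixed.

**8 to 5 and 6.** The C5–C6 bond is cut to an acyl donor, Weinreb amide 5, and a three-carbon nucleophile with a masked methyl ketone, made from chloride 6 through Grignard reagent 7.

**5 to 1 and 2 (through 4 and 3).** The C10–C11 bond is cut by a retro-aldol to aldehyde 1 and the isobutyrate ketene silyl acetal 2. This enantioselective aldol sets C10, the stereocentre from which all the others follow.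

## Alternatives that were turned down

**Alternative 1:** cathodic reductive coupling of an aldehyde and an enone (disconnection C9–C10).
- Forward key step: controlled-potential reduction of keto aldehyde A2 (vinyl ketone on C6, aldehyde on C11) at a carbon cathode gives the enone radical anion. Its β carbon C9 adds to the aldehyde carbon C10 and closes ring A as the 4-hydroxycyclohexanone A1.
- For it: ring B arrives finished, with the C2=C3 alkene and the C3 methyl in place. On ring B it is stronger than the chosen route, which spends three steps turning a C2 ketone into that alkene. It also needs no photochemical equipment.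
- Against it: the spiro carbon C6 must already be a stereocentre in A2. It is a quaternary carbon whose two ring arms differ only by a remote alkene, and no reliable asymmetric entry to it is apparent. The C10 configuration then depends on 1,3-induction in a radical-anion addition to a neopentyl aldehyde. The C7 ketone of A1 still has to be methylenated next to the quaternary C6, and the same inversion at C10 remains.
- Comparison: the chosen strategy reverses the order of stereocontrol. C10 is set first by a dependable aldol and then directs C6, and the methylidene comes from the fragmentation itself.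

**Alternative 2:** sultone-tethered intramolecular Diels–Alder reaction (disconnection C6–C5 and C3–C4).
- Forward key step: heating triene A4 (2-silyloxy diene C6=C1–C2=C3 exocyclic to ring A, vinylsulfonate on the C7 oxygen) forms ring B and a five-membered sultone in A3.
- For it: the tether relays a carbinol stereocentre (C7) to C6, which is as strong as the relay from C10 in the chosen route. It is stronger in that the C3 methyl and a regiodefined C1=C2 silyl enol ether come with the ring.
- Against it: the diene terminus C6 is fully substituted and flanked by the quaternary C11, so both the s-cis diene and the concerted bond formation at C6 are strained. Afterwards the sultone has to be dismantled (C5–S reduction, C7–O to ketone, then methylenation of a hindered ketone). The C10 ketal has to become the bromide, with its configuration set late by substrate control alone. The enol ether returns a C2 ketone, so the ketone-to-alkene work of the chosen route is still required.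
- Comparison: the sequence after the key step is clearly longer. The chosen route gets the methylidene directly and carries C10 from the first step.

**Alternative 3:** manganese-mediated oxidative radical bicyclisation (disconnection C1–C2 and C6–C7).
- Forward key step: Mn(OAc)3 (trivalent manganese) in ethanol oxidises the acyclic β-keto ester A6 to a C2 radical. It adds 6-endo to C1 of the 1,1-disubstituted alkene; the tertiary C6 radical adds 6-exo-dig to the alkyne, and the vinyl radical takes a hydrogen atom from the solvent, giving A5.
- For it: both rings, the spiro carbon and the methylidene come from an acyclic chain in one step, so it is stronger on step economy of ring construction. The oxygen ends at C3, where the carbinol sits, with a carboxyl handle at C2; the ring B oxidation pattern is therefore closer to the target than the C2 ketone of the chosen route.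
- Against it: the tertiary C6 radical, flanked by the quaternary C11, must add to the alkyne faster than trivalent manganese oxidises it to a cation. The chiral ester controls C2, which is later destroyed, while C6 is decided in the second closure by C10 through a flexible chair, so two control elements may oppose each other. Later steps are also weak: methyl addition to an enolisable β-keto ester, and a decarboxylative bromination at C2 through a radical of open facial selectivity.
- Comparison: the chosen route forms the C6–C7 bond from an excited state that is little affected by congestion, uses one stereocontrol element, and its diradical can revert when the geometry is wrong.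

Key step: step 7

## Route

**Step 1**
Reactants: 1 pent-4-ynal; 2 1-methoxy-2-methyl-1-(trimethylsilyloxy)prop-1-ene
Product: 3 methyl (3R)-3-hydroxy-2,2-dimethylhept-6-ynoate
Conditions: N-Ts-L-valine, BH3·THF, CH2Cl2, rt; then 1 and 2, −78 °C; aqueous buffer, then dilute HCl–THF
Reagents that add atoms: none
Why: Asymmetric Mukaiyama aldol in the Kiyooka variant: the N-sulfonyl valine oxazaborolidinone activates the aldehyde and shields one face, and the L-valine reagent is expected to give the 3R carbinol (to be confirmed as Mosher esters; the D-valine reagent gives the antipode). The borane is consumed in forming the promoter before 1 is added, so the alkyne should not be hydroborated.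

**Step 2**
Reactants: 3 methyl (3R)-3-hydroxy-2,2-dimethylhept-6-ynoate
Product: 4 methyl (3R)-3-(tert-butyldimethylsilyloxy)-2,2-dimethylhept-6-ynoate
Conditions: TBSOTf, 2,6-lutidine, CH2Cl2, −78 → 0 °C
Reagents that add atoms: tert-butyldimethylsilyl trifluoromethanesulfonate, CC(C)(C)[Si](C)(C)OS(=O)(=O)C(F)(F)F
Why: Silylation of a hindered secondary alcohol beside a quaternary carbon needs the silyl triflate; the resulting ether should survive every step up to step 12.

**Step 3**
Reactants: 4 methyl (3R)-3-(tert-butyldimethylsilyloxy)-2,2-dimethylhept-6-ynoate
Product: 5 (3R)-3-(tert-butyldimethylsilyloxy)-N-methoxy-N,2,2-trimethylhept-6-ynamide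
Conditions: MeNH(OMe)·HCl, AlMe3, CH2Cl2, 0 → 40 °C
Reagents that add atoms: N,O-dimethylhydroxylamine hydrochloride, CNOC.Cl
Why: Aluminium amide aminolysis of an ester (Weinreb amidation) works on α,α-disubstituted esters where milder amide reagents stall; the terminal alkyne and the silyl ether are inert to AlMe3 at this temperature.

**Step 4**
Reactants: 5 (3R)-3-(tert-butyldimethylsilyloxy)-N-methoxy-N,2,2-trimethylhept-6-ynamide; 6 2-(3-chloropropyl)-2-methyl-1,3-dioxolane
Product: 8 (6R)-6-(tert-butyldimethylsilyloxy)-5,5-dimethyl-1-(2-methyl-1,3-dioxolan-2-yl)dec-9-yn-4-one, via Grignard reagent 7 (not isolated)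
Conditions: 6, Mg, I2 (cat.), THF, reflux; then 5 (7 in threefold excess), THF, 0 °C → rt; aq. NH4Cl
Reagents that add atoms: none
Why: Acylation of a Grignard reagent by a Weinreb amide; the chelated tetrahedral adduct prevents a second addition. One equivalent of 7 is used up by the acetylenic C–H, which is restored on work-up.

**Step 5**
Reactants: 8 (6R)-6-(tert-butyldimethylsilyloxy)-5,5-dimethyl-1-(2-methyl-1,3-dioxolan-2-yl)dec-9-yn-4-one
Product: 10 3-[(3R)-3-(tert-butyldimethylsilyloxy)-2-methylhept-6-yn-2-yl]cyclohex-2-en-1-one, via diketone 9 (not isolated)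
Conditions: 1 M HCl, THF, rt; then KOH, MeOH, 60 °C
Reagents that add atoms: water, O
Why: Acid unmasks the methyl ketone; under base the only six-membered aldol of 9 is attack of the methyl ketone enolate (future C1) on the C6 carbonyl, and dehydration gives the enone (intramolecular aldol condensation). Attack on a ketone with an α-quaternary carbon is the situation met in Robinson annulations of 2,2-disubstituted 1,3-diketones, and C10 cannot eliminate or epimerise because C11 carries no hydrogen.

**Step 6**
Reactants: 10 3-[(3R)-3-(tert-butyldimethylsilyloxy)-2-methylhept-6-yn-2-yl]cyclohex-2-en-1-one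
Product: 11 3-[(3R)-6-acetoxy-3-(tert-butyldimethylsilyloxy)-2-methylhept-6-en-2-yl]cyclohex-2-en-1-one
Conditions: AcOH, [RuCl2(p-cymene)]2 (cat.), P(2-furyl)3, Na2CO3 (cat.), toluene, 50 °C
Reagents that add atoms: acetic acid, CC(=O)O
Why: Ruthenium-catalysed Markovnikov addition of a carboxylic acid to a terminal alkyne gives the 1,1-disubstituted enol acetate (C7 acetate, C14 methylene). Enone and silyl ether are inert, and the labile enol ester is made only after all basic steps.

**Step 7 (key step)**
Reactants: 11 3-[(3R)-6-acetoxy-3-(tert-butyldimethylsilyloxy)-2-methylhept-6-en-2-yl]cyclohex-2-en-1-one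
Product: 12 (1S,3R,6R,8S)-3-(tert-butyldimethylsilyloxy)-2,2-dimethyl-9-oxotricyclo[6.4.0.0^1,6]dodecan-6-yl acetate (cyclobutane C6–C7–C14–C1 cis-fused to rings A and B, C7 acetate, C2 ketone, C1 on C6 trans to the C10 silyloxy group)
Conditions: hν (350 nm, Pyrex), degassed CH2Cl2, high dilution, −20 °C
Reagents that add atoms: none
Why: Excitation of the enone and intersystem crossing give the triplet, whose β carbon C6 bonds to the internal alkene carbon C7; the triplet 1,4-diradical (C1 α-keto radical, C14 primary radical) closes the C1–C14 bond after spin inversion or falls back to 11. The closest known reaction type is the intramolecular enone–alkene [2+2] photocycloaddition of 3-alkenylcyclohexenones that carry a 2-substituted 1-alkene, which is known to join two fully substituted carbons and accepts enol esters as alkene partners. Ring A closes in the 6-exo mode over the four-atom tether C11–C10–C9–C8 (straight adduct), and the cyclobutane C6–C7–C14–C1 closes by recombination of the 1,4-diradical. The step needs the straight and not the crossed regiochemistry: the tether length (the crossed adduct would need a seven-membered first closure) and the head-to-tail preference of an oxygen-bearing alkene carbon for the enone β carbon point the same way. C6 is controlled by C10: in the chair-like tether the silyloxy group is equatorial and C14 is equatorial on C7 (acetate axial), because an axial C14 would be 1,3-diaxial to a C11 methyl, and cyclobutane closure then requires C1 axial on ring A, trans to the C10 oxygen, which is the arrangement that becomes 6R in 13 and in the target. C7 and C1 are fixed relative to C6 by the cis fusion of the four-membered ring and are erased in step 8, so only the C6/C10 relation has to be selective. Diradicals from tether conformers that cannot close revert to 11, which acts as an error correction. The excited-state step is chosen because it tolerates the three contiguous fully substituted carbons C11, C6 and C7 that block polar additions to C6.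

**Step 8**
Reactants: 12 (1S,3R,6R,8S)-3-(tert-butyldimethylsilyloxy)-2,2-dimethyl-9-oxotricyclo[6.4.0.0^1,6]dodecan-6-yl acetate
Product: 13 (6R,10R)-10-(tert-butyldimethylsilyloxy)-11,11-dimethyl-7-methylidenespiro[5.5]undecan-2-one
Conditions: SmI2 (2.5 equiv), THF–HMPA, −78 → 0 °C; aq. NH4Cl
Reagents that add atoms: none
Why: Electron transfer from SmI2 (divalent samarium) gives the C2 ketyl, which cuts the strained cyclobutane bond C1–C14 (the bond external to ring B, aligned with the ketyl); the C14 radical is reduced to the organosamarium, which expels the C7 acetate and forms the C7=C14 methylidene, and the samarium enolate is protonated at C1 on work-up. Both parts are known reaction types (SmI2 opening of cyclobutyl ketones, β-elimination of β-acyloxy organosamariums). C7 and C1 stop being stereocentres, and C6 and C10 are not touched.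

**Step 9**
Reactants: 13 (6R,10R)-10-(tert-butyldimethylsilyloxy)-11,11-dimethyl-7-methylidenespiro[5.5]undecan-2-one
Product: 17 (6R,10R)-10-(tert-butyldimethylsilyloxy)-11,11-dimethyl-3,7-dimethylidenespiro[5.5]undecan-2-one, via lithium enolate 14 (not isolated), via Mannich base 15 (not isolated), via methiodide 16 (not isolated)
Conditions: LDA, THF, −78 °C; CH2=NMe2+ I−, −78 °C → rt; MeI, rt; DBU, rt
Reagents that add atoms: N,N-dimethylmethyleneiminium iodide (Eschenmoser's salt), C=[N+](C)C.[I-]
Why: Kinetic deprotonation should occur at C3 because C1 is neopentyl, next to the spiro carbon; Mannich alkylation, quaternisation and E1cB elimination are the standard α-methylenation of a ketone. The new carbon is the future C3 methyl (C15).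

**Step 10**
Reactants: 17 (6R,10R)-10-(tert-butyldimethylsilyloxy)-11,11-dimethyl-3,7-dimethylidenespiro[5.5]undecan-2-one
Product: 19 (6R,10R)-10-(tert-butyldimethylsilyloxy)-3,11,11-trimethyl-7-methylidenespiro[5.5]undec-2-en-2-yl trifluoromethanesulfonate, via lithium enolate 18 (not isolated)
Conditions: L-Selectride (LiBH(s-Bu)3), THF, −78 °C; then PhNTf2, −78 → 0 °C
Reagents that add atoms: N-phenylbis(trifluoromethanesulfonimide), O=S(=O)(N(c1ccccc1)S(=O)(=O)C(F)(F)F)C(F)(F)F
Why: Conjugate hydride addition to the s-cis exocyclic enone turns the methylidene into the C3 methyl and generates the C2=C3 enolate regiospecifically; O-triflation fixes it as the tetrasubstituted enol triflate. No choice between C1 and C3 arises, unlike direct enolisation of a 3-methyl ketone.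

**Step 11**
Reactants: 19 (6R,10R)-10-(tert-butyldimethylsilyloxy)-3,11,11-trimethyl-7-methylidenespiro[5.5]undec-2-en-2-yl trifluoromethanesulfonate
Product: 20 tert-butyldimethyl{[(6R,10R)-3,11,11-trimethyl-7-methylidenespiro[5.5]undec-2-en-10-yl]oxy}silane
Conditions: Pd(OAc)2 (cat.), PPh3, n-Bu3N, HCO2H, DMF, 60 °C
Reagents that add atoms: none
Why: Palladium-catalysed formate reduction of an enol triflate (oxidative addition to zerovalent palladium formed in situ, formate exchange, loss of CO2, C–H reductive elimination) gives the C2=C3 alkene with the methyl on C3. The isolated alkene and the silyl ether are inert.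

**Step 12**
Reactants: 20 tert-butyldimethyl{[(6R,10R)-3,11,11-trimethyl-7-methylidenespiro[5.5]undec-2-en-10-yl]oxy}silane
Product: 21 (6R,10R)-3,11,11-trimethyl-7-methylidenespiro[5.5]undec-2-en-10-ol
Conditions: TBAF, THF, 50 °C
Reagents that add atoms: none
Why: Fluoride cleavage of the silyl ether; warming is needed because the ether is secondary and neopentyl. C10 keeps its R configuration.

**Step 13**
Reactants: 21 (6R,10R)-3,11,11-trimethyl-7-methylidenespiro[5.5]undec-2-en-10-ol
Product: 22 (6R,10S)-10-bromo-3,11,11-trimethyl-7-methylidenespiro[5.5]undec-2-ene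
Conditions: CBr4, PPh3, toluene, 60 °C
Reagents that add atoms: carbon tetrabromide, BrC(Br)(Br)Br
Why: Appel reaction: the alkoxyphosphonium ion from 21 is displaced by bromide with inversion (SN2), turning 10R into 10S and leaving bromine equatorial and cis to C1. A non-polar, acid-free medium is used so that no carbocation forms beside the quaternary C11.

**Step 14**
Reactants: 22 (6R,10S)-10-bromo-3,11,11-trimethyl-7-methylidenespiro[5.5]undec-2-ene
Product: 23 (2R,3R,6R,10S)-2,10-dibromo-3,11,11-trimethyl-7-methylidenespiro[5.5]undecan-3-ol (target)
Conditions: NBS (1.0 equiv), acetone–H2O, 0 °C, dark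
Reagents that add atoms: N-bromosuccinimide, O=C1CCC(=O)N1Br; water, O
Why: Bromohydrin formation: in 22 the ring A chair with equatorial C10 bromine turns the C7=C14 bond over the C1–C2 edge of ring B, so the bromonium ion should form on the opposite (C11) face of C2=C3, and water opens it anti at the tertiary C3 (Markovnikov), giving 2R,3R. The trisubstituted ring alkene is more electron-rich and far less hindered than the neopentyl C7=C14 alkene, which should not react with one equivalent at 0 °C.

## Compound list

1 | pent-4-ynal | C#CCCC=O | starting material
2 | 1-methoxy-2-methyl-1-(trimethylsilyloxy)prop-1-ene | COC(O[Si](C)(C)C)=C(C)C | starting material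
3 | methyl (3R)-3-hydroxy-2,2-dimethylhept-6-ynoate | COC(=O)C(C)(C)[C@H](O)CCC#C | intermediate
4 | methyl (3R)-3-(tert-butyldimethylsilyloxy)-2,2-dimethylhept-6-ynoate | COC(=O)C(C)(C)[C@H](O[Si](C)(C)C(C)(C)C)CCC#C | intermediate
5 | (3R)-3-(tert-butyldimethylsilyloxy)-N-methoxy-N,2,2-trimethylhept-6-ynamide | CON(C)C(=O)C(C)(C)[C@H](O[Si](C)(C)C(C)(C)C)CCC#C | intermediate
6 | 2-(3-chloropropyl)-2-methyl-1,3-dioxolane | CC1(CCCCl)OCCO1 | starting material
7 | [3-(2-methyl-1,3-dioxolan-2-yl)propyl]magnesium chloride | CC1(CCC[Mg]Cl)OCCO1 | intermediate (not isolated)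
8 | (6R)-6-(tert-butyldimethylsilyloxy)-5,5-dimethyl-1-(2-methyl-1,3-dioxolan-2-yl)dec-9-yn-4-one | CC1(CCCC(=O)C(C)(C)[C@H](O[Si](C)(C)C(C)(C)C)CCC#C)OCCO1 | intermediate
9 | (8R)-8-(tert-butyldimethylsilyloxy)-7,7-dimethyldodec-11-yne-2,6-dione | CC(=O)CCCC(=O)C(C)(C)[C@H](O[Si](C)(C)C(C)(C)C)CCC#C | intermediate (not isolated)
10 | 3-[(3R)-3-(tert-butyldimethylsilyloxy)-2-methylhept-6-yn-2-yl]cyclohex-2-en-1-one | O=C1C=C(CCC1)C(C)(C)[C@H](O[Si](C)(C)C(C)(C)C)CCC#C | intermediate
11 | 3-[(3R)-6-acetoxy-3-(tert-butyldimethylsilyloxy)-2-methylhept-6-en-2-yl]cyclohex-2-en-1-one | O=C1C=C(CCC1)C(C)(C)[C@H](O[Si](C)(C)C(C)(C)C)CCC(=C)OC(C)=O | intermediate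
12 | (1S,3R,6R,8S)-3-(tert-butyldimethylsilyloxy)-2,2-dimethyl-9-oxotricyclo[6.4.0.0^1,6]dodecan-6-yl acetate | O=C1CCC[C@@]23[C@@H]1C[C@]2(OC(C)=O)CC[C@@H](O[Si](C)(C)C(C)(C)C)C3(C)C | intermediate
13 | (6R,10R)-10-(tert-butyldimethylsilyloxy)-11,11-dimethyl-7-methylidenespiro[5.5]undecan-2-one | C=C1CC[C@@H](O[Si](C)(C)C(C)(C)C)C(C)(C)[C@@]12CCCC(=O)C2 | intermediate
14 | lithium enolate of 13 (C2=C3) | [Li+].C=C1CC[C@@H](O[Si](C)(C)C(C)(C)C)C(C)(C)[C@@]12CCC=C([O-])C2 | intermediate (not isolated)
15 | (6R,10R)-10-(tert-butyldimethylsilyloxy)-3-[(dimethylamino)methyl]-11,11-dimethyl-7-methylidenespiro[5.5]undecan-2-one (C3 epimers) | C=C1CC[C@@H](O[Si](C)(C)C(C)(C)C)C(C)(C)[C@@]12CCC(CN(C)C)C(=O)C2 | intermediate (not isolated)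
16 | trimethylammonium iodide of 15 | C=C1CC[C@@H](O[Si](C)(C)C(C)(C)C)C(C)(C)[C@@]12CCC(C[N+](C)(C)C)C(=O)C2.[I-] | intermediate (not isolated)
17 | (6R,10R)-10-(tert-butyldimethylsilyloxy)-11,11-dimethyl-3,7-dimethylidenespiro[5.5]undecan-2-one | C=C1CC[C@@H](O[Si](C)(C)C(C)(C)C)C(C)(C)[C@@]12CCC(=C)C(=O)C2 | intermediate
18 | lithium (6R,10R)-10-(tert-butyldimethylsilyloxy)-3,11,11-trimethyl-7-methylidenespiro[5.5]undec-2-en-2-olate | [Li+].C=C1CC[C@@H](O[Si](C)(C)C(C)(C)C)C(C)(C)[C@@]12CCC(C)=C([O-])C2 | intermediate (not isolated)
19 | (6R,10R)-10-(tert-butyldimethylsilyloxy)-3,11,11-trimethyl-7-methylidenespiro[5.5]undec-2-en-2-yl trifluoromethanesulfonate | C=C1CC[C@@H](O[Si](C)(C)C(C)(C)C)C(C)(C)[C@@]12CCC(C)=C(OS(=O)(=O)C(F)(F)F)C2 | intermediate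
20 | tert-butyldimethyl{[(6R,10R)-3,11,11-trimethyl-7-methylidenespiro[5.5]undec-2-en-10-yl]oxy}silane | C=C1CC[C@@H](O[Si](C)(C)C(C)(C)C)C(C)(C)[C@@]12CCC(C)=CC2 | intermediate
21 | (6R,10R)-3,11,11-trimethyl-7-methylidenespiro[5.5]undec-2-en-10-ol | C=C1CC[C@@H](O)C(C)(C)[C@@]12CCC(C)=CC2 | intermediate
22 | (6R,10S)-10-bromo-3,11,11-trimethyl-7-methylidenespiro[5.5]undec-2-ene | C=C1CC[C@H](Br)C(C)(C)[C@@]12CCC(C)=CC2 | intermediate
23 | (2R,3R,6R,10S)-2,10-dibromo-3,11,11-trimethyl-7-methylidenespiro[5.5]undecan-3-ol | C=C1CC[C@H](Br)C(C)(C)[C@@]12CC[C@@](C)(O)[C@H](Br)C2 | target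

## Step count and least certain steps

Total step count: 14. Longest linear sequence: 14 steps (1 to 23; reagent 7 is made in the flask in step 4).

**Step 7 (key step).**
- What may go wrong: modest facial selectivity at C6, because the preference for the chair-like tether with equatorial silyloxy group and equatorial C14 is only a few conformational interactions wide. The congestion around C6/C7/C11 may also let the 1,4-diradical revert or disproportionate by hydrogen transfer instead of closing.
- Fallback: from alkyne enone 10, a tin-mediated radical cyclisation. Bu3SnH/AIBN (benzene, 80 °C) adds a stannyl radical to C14; the C7 vinyl radical closes ring A by 6-exo addition to the enone β carbon C6 and gives (6S,10R)-10-(tert-butyldimethylsilyloxy)-11,11-dimethyl-7-[(tributylstannyl)methylidene]spiro[5.5]undecan-2-one F1 (same spatial arrangement at C6 as 13). Protodestannylation with HCl in CH2Cl2 returns the route at 13, bypassing 11 and 12.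

**Step 13.**
- What may go wrong: slow displacement at the neopentyl C10, so that E2 elimination towards C9 or ionisation with methyl migration from C11 overtakes substitution. Backside attack needs the ring A chair with the axial leaving group, and the approach passes an axial C11 methyl.
- Fallback: from 21, a separate sulfonate activation. ClCH2SO2Cl/pyridine gives (6R,10R)-3,11,11-trimethyl-7-methylidenespiro[5.5]undec-2-en-10-yl chloromethanesulfonate F2, a small and highly nucleofugal ester. LiBr in DMF displaces it with inversion and returns the route at 22.

**Step 14.**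
- What may go wrong: the desired capture of the C11-face bromonium ion by water at C3 is not the trans-diaxial opening of the preferred ring B chair (the product is the diequatorial bromohydrin). Capture may therefore be slow, and the bromonium ion on the more hindered C7 face, or bromination at C7=C14, may leak through, lowering facial and site selectivity.
- Fallback: a route without electrophilic bromine, in which the C2 oxygen directs the C3 oxygen and bromide enters as a nucleophile; it sets out from 17 and returns at 23.
  - DIBAL-H (i-Bu2AlH, toluene, −78 °C) delivers hydride from the C11 face and gives allylic alcohol (2S,6R,10R)-10-(tert-butyldimethylsilyloxy)-11,11-dimethyl-3,7-dimethylidenespiro[5.5]undecan-2-ol F3.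
  - VO(acac)2/t-BuOOH gives the syn epoxy alcohol F4.
  - LiAlH4 opens the oxirane at its CH2 to the cis-diol (2S,3R,6R,10R)-10-(tert-butyldimethylsilyloxy)-3,11,11-trimethyl-7-methylidenespiro[5.5]undecane-2,3-diol F5.
  - 1,1'-Sulfonyldiimidazole/NaH gives the cyclic sulfate F6.
  - LiBr attacks the secondary C2 with inversion to the lithium bromo sulfate F7, and dilute H2SO4 hydrolyses it to (2R,3R,6R,10R)-2-bromo-10-(tert-butyldimethylsilyloxy)-3,11,11-trimethyl-7-methylidenespiro[5.5]undecan-3-ol F8.
  - HF·pyridine gives the diol (2R,3R,6R,10R)-2-bromo-3,11,11-trimethyl-7-methylidenespiro[5.5]undecane-3,10-diol F9.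
  - Appel bromination at C10 as in step 13 (the tertiary carbinol is inert) gives 23.

**Step 10.**
- What may go wrong: 1,2-reduction of the carbonyl instead of conjugate reduction, or proton transfer that scrambles the enolate before it is triflated.
- Fallback: from 13, LDA then MeI gives the 3-methyl ketone (6R,10R)-10-(tert-butyldimethylsilyloxy)-3,11,11-trimethyl-7-methylidenespiro[5.5]undecan-2-one F10 (C3 epimers). Triflation under equilibrating conditions (Tf2O, 2,6-di-tert-butyl-4-methylpyridine, CH2Cl2) favours the more substituted enol triflate and returns the route at 19.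

## Further compounds

F1 | step 7 | (6S,10R)-10-(tert-butyldimethylsilyloxy)-11,11-dimethyl-7-[(tributylstannyl)methylidene]spiro[5.5]undecan-2-one | CCCC[Sn](CCCC)(CCCC)C=C1CC[C@@H](O[Si](C)(C)C(C)(C)C)C(C)(C)[C@@]12CCCC(=O)C2
F2 | step 13 | (6R,10R)-3,11,11-trimethyl-7-methylidenespiro[5.5]undec-2-en-10-yl chloromethanesulfonate | C=C1CC[C@@H](OS(=O)(=O)CCl)C(C)(C)[C@@]12CCC(C)=CC2
F3 | step 14 | (2S,6R,10R)-10-(tert-butyldimethylsilyloxy)-11,11-dimethyl-3,7-dimethylidenespiro[5.5]undecan-2-ol | C=C1CC[C@@H](O[Si](C)(C)C(C)(C)C)C(C)(C)[C@@]12CCC(=C)[C@@H](O)C2
F4 | step 14 | syn epoxy alcohol of F3 (oxirane spiro-fused at C3, its oxygen cis to the C2 hydroxyl) | C=C1CC[C@@H](O[Si](C)(C)C(C)(C)C)C(C)(C)[C@@]12CC[C@]3(CO3)[C@@H](O)C2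
F5 | step 14 | (2S,3R,6R,10R)-10-(tert-butyldimethylsilyloxy)-3,11,11-trimethyl-7-methylidenespiro[5.5]undecane-2,3-diol | C=C1CC[C@@H](O[Si](C)(C)C(C)(C)C)C(C)(C)[C@@]12CC[C@@](C)(O)[C@@H](O)C2
F6 | step 14 | cyclic sulfate of F5 | C=C1CC[C@@H](O[Si](C)(C)C(C)(C)C)C(C)(C)[C@@]12CC[C@@](C)(O4)[C@@H](OS4(=O)=O)C2
F7 | step 14 | lithium (2R,3R,6R,10R)-2-bromo-10-(tert-butyldimethylsilyloxy)-3,11,11-trimethyl-7-methylidenespiro[5.5]undecan-3-yl sulfate | [Li+].C=C1CC[C@@H](O[Si](C)(C)C(C)(C)C)C(C)(C)[C@@]12CC[C@@](C)(OS(=O)(=O)[O-])[C@H](Br)C2
F8 | step 14 | (2R,3R,6R,10R)-2-bromo-10-(tert-butyldimethylsilyloxy)-3,11,11-trimethyl-7-methylidenespiro[5.5]undecan-3-ol | C=C1CC[C@@H](O[Si](C)(C)C(C)(C)C)C(C)(C)[C@@]12CC[C@@](C)(O)[C@H](Br)C2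
F9 | step 14 | (2R,3R,6R,10R)-2-bromo-3,11,11-trimethyl-7-methylidenespiro[5.5]undecane-3,10-diol | C=C1CC[C@@H](O)C(C)(C)[C@@]12CC[C@@](C)(O)[C@H](Br)C2
F10 | step 10 | (6R,10R)-10-(tert-butyldimethylsilyloxy)-3,11,11-trimethyl-7-methylidenespiro[5.5]undecan-2-one (C3 epimers) | C=C1CC[C@@H](O[Si](C)(C)C(C)(C)C)C(C)(C)[C@@]12CCC(C)C(=O)C2
A1 | alternative 1 | (6S,10R)-10-hydroxy-3,11,11-trimethylspiro[5.5]undec-2-en-7-one | O=C1CC[C@@H](O)C(C)(C)[C@@]12CCC(C)=CC2
A2 | alternative 1 | 2-methyl-2-[4-methyl-1-(prop-2-enoyl)cyclohex-3-en-1-yl]propanal (single C6 enantiomer) | O=CC(C)(C)[C@@]1(C(=O)C=C)CC=C(C)CC1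
A3 | alternative 2 | spiro tricyclic sultone with ring B silyl enol ether at C1=C2 and C10 ketal | C[C@H]1C[C@@H]2S(=O)(=O)O[C@H]3CCC4(OCCO4)C(C)(C)[C@@]23C=C1O[Si](C)(C)C(C)(C)C
A4 | alternative 2 | ring A ethenesulfonate carrying the exocyclic 2-silyloxy diene (diene geometry not specified) | C=CS(=O)(=O)O[C@H]1CCC2(OCCO2)C(C)(C)C1=CC(O[Si](C)(C)C(C)(C)C)=CC
A5 | alternative 3 | spiro[5.5]undecane keto ester with C3 ketone, C2 8-phenylmenthyl ester, C7 methylidene and C10 silyl ether | C=C1CC[C@@H](O[Si](C)(C)C(C)(C)C)C(C)(C)[C@@]12CCC(=O)[C@H](C(=O)O[C@@H]3C[C@H](C)CC[C@H]3C(C)(C)c3ccccc3)C2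
A6 | alternative 3 | acyclic 8-phenylmenthyl β-keto ester with 1,1-disubstituted alkene, (R)-silyloxy carbinol and terminal alkyne | C=C(CCC(=O)CC(=O)O[C@@H]1C[C@H](C)CC[C@H]1C(C)(C)c1ccccc1)C(C)(C)[C@H](O[Si](C)(C)C(C)(C)C)CCC#C
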